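**Plan**
- Retrosynthesis: after removal of the three O-protecting groups, ring B is cut at C1'–C2' and C5'–C6'. This leaves a four-carbon diene (C2'–C5') that carries ring D, and a nitrovinyl group on C3 of the chromone (rings A and C).
- Enabling feature: C3', C4' and C5' of ring B carry in a row a hydroxyl, the ring D ether oxygen and the ring D CH2. C2'–C3'–C4'–C5' is therefore the silyl enol ether of a 6-acetyl-3,4-dihydro-2H-pyran, and C1' and C6' are the two alkene carbons of the nitrovinyl group.
- Diene branch: glutaric anhydride → gem-dimethyl lactone → lactol → dihydropyran (ring D) → 6-acetyl derivative → silyloxy diene.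
- Dienophile branch: 2,4,6-trihydroxyacetophenone → dibenzyl ether → 3-formylchromone (ring C closed by Vilsmeier–Haack reaction) → E-nitroalkene (Henry condensation).
- Ring B is made last by [4+2] cycloaddition, followed in the same flask by DDQ and then DBU. Fluoride and hydrogenolysis then free the three phenols.
- Stereochemistry: the target has no stereocentre. Only the E geometry of the nitroalkene (thermodynamic) is set, and the stereocentres of the cycloadduct are erased on aromatisation.

Key step: step 9

Remark: ring B positions are numbered C1'–C6' as in the isoflavone; compounds 4, 14, 16 and 17 are racemic.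

**Route**

Step 1
Reactants: 1 glutaric anhydride
Product: 3 6,6-dimethyltetrahydro-2H-pyran-2-one, via 5-hydroxy-5-methylhexanoic acid 2 (not isolated)
Conditions: MeMgBr (2.2 equiv), THF, −20 °C to rt; then 2 M HCl, rt
Reagents that add atoms: methylmagnesium bromide, C[Mg]Br
Why: Grignard addition to a cyclic anhydride: the first equivalent opens the ring to the 5-oxohexanoate, whose carboxylate is inert, the second adds to the ketone, and acidification lets the tertiary δ-hydroxy acid 2 lactonise.

Step 2
Reactants: 3 6,6-dimethyltetrahydro-2H-pyran-2-one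
Product: 4 6,6-dimethyltetrahydro-2H-pyran-2-ol
Conditions: i-Bu2AlH (1.1 equiv), CH2Cl2, −78 °C; aq. potassium sodium tartrate
Reagents that add atoms: none
Why: partial reduction of a lactone with i-Bu2AlH, whose tetrahedral aluminium hemiacetal is stable at −78 °C and should give the lactol on work-up.

Step 3
Reactants: 4 6,6-dimethyltetrahydro-2H-pyran-2-ol
Product: 5 2,2-dimethyl-3,4-dihydro-2H-pyran
Conditions: MsCl, Et3N, CH2Cl2, 0 °C to reflux; distillation
Reagents that add atoms: none
Why: dehydration of a lactol to the cyclic enol ether by sulfonylation of the anomeric hydroxyl and amine-induced elimination, the volatile product being taken off by distillation.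

Step 4
Reactants: 5 2,2-dimethyl-3,4-dihydro-2H-pyran
Product: 7 1-(6,6-dimethyl-5,6-dihydro-4H-pyran-2-yl)ethan-1-one, via (6,6-dimethyl-5,6-dihydro-4H-pyran-2-yl)lithium 6 (not isolated)
Conditions: t-BuLi (1.2 equiv), THF/pentane, −78 to 0 °C; then MeC(O)N(OMe)Me, −78 °C to rt; aq. NH4Cl
Reagents that add atoms: N-methoxy-N-methylacetamide, CC(=O)N(C)OC
Why: α-lithiation of a cyclic enol ether at the oxygen-bearing vinylic carbon, then acylation with an N-methoxy-N-methylamide whose chelated tetrahedral adduct prevents a second addition.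

Step 5
Reactants: 7 1-(6,6-dimethyl-5,6-dihydro-4H-pyran-2-yl)ethan-1-one
Product: 8 tert-butyl{[1-(6,6-dimethyl-5,6-dihydro-4H-pyran-2-yl)ethenyl]oxy}dimethylsilane
Conditions: TBSOTf (1.2 equiv), Et3N (2 equiv), CH2Cl2, 0 °C; distillation or Et3N-deactivated silica
Reagents that add atoms: tert-butyldimethylsilyl trifluoromethanesulfonate, CC(C)(C)[Si](C)(C)OS(=O)(=O)C(F)(F)F
Why: soft enolisation of a methyl enone (O-silylation, then deprotonation of the methyl group, which is faster than γ-deprotonation in the ring) should give the cross-conjugated 2-silyloxy diene; the tert-butyldimethylsilyl group is chosen so that the enol ether survives heating and the later aryl silyl ether survives DBU.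

Step 6
Reactants: 9 2,4,6-trihydroxyacetophenone
Product: 10 1-[2,4-bis(benzyloxy)-6-hydroxyphenyl]ethan-1-one
Conditions: BnBr (2.05 equiv), K2CO3, DMF, rt
Reagents that add atoms: benzyl bromide, BrCc1ccccc1
Why: Williamson ether synthesis that should stop at the dibenzyl ether, because the last ortho hydroxyl is held in a hydrogen bond to the acetyl carbonyl; this free hydroxyl is the one needed to close ring C.

Step 7
Reactants: 10 1-[2,4-bis(benzyloxy)-6-hydroxyphenyl]ethan-1-one
Product: 12 5,7-bis(benzyloxy)-4-oxo-4H-chromene-3-carbaldehyde, via chromon-3-ylmethylidene iminium chloride 11 (not isolated)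
Conditions: POCl3 (3 equiv), DMF, 0 to 50 °C; then ice-water
Reagents that add atoms: N,N-dimethylformamide, CN(C)C=O; water, O
Why: Vilsmeier–Haack reaction of a 2-hydroxyacetophenone: the methyl group is aminomethylenated twice, the phenol closes ring C on one iminium carbon with loss of dimethylamine, and water hydrolyses the remaining iminium 11 to the aldehyde.

Step 8
Reactants: 12 5,7-bis(benzyloxy)-4-oxo-4H-chromene-3-carbaldehyde; 13 nitromethane
Product: 15 (E)-5,7-bis(benzyloxy)-3-(2-nitroethenyl)-4H-chromen-4-one, via β-nitro alcohol 14 (not isolated)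
Conditions: MeNO2 (5 equiv), Et3N (0.2 equiv), THF, 0 °C; evaporate; then MsCl, Et3N, CH2Cl2, −10 °C
Reagents that add atoms: none
Why: Henry (nitroaldol) reaction followed by sulfonylation and E1cB elimination of the β-nitro alcohol should give the conjugated nitroalkene as its more stable E isomer; only catalytic amine at low temperature is used in the first stage to spare C2 of the chromone.

Step 9
Reactants: 8 tert-butyl{[1-(6,6-dimethyl-5,6-dihydro-4H-pyran-2-yl)ethenyl]oxy}dimethylsilane; 15 (E)-5,7-bis(benzyloxy)-3-(2-nitroethenyl)-4H-chromen-4-one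
Product: 18 5,7-bis(benzyloxy)-3-[8-(tert-butyldimethylsilyloxy)-2,2-dimethylchroman-6-yl]-4H-chromen-4-one, via nitrocyclohexene cycloadduct 16 (not isolated), via nitrocyclohexadiene 17 (not isolated)
Conditions: 15 (1.1 equiv), toluene, 80 °C; then DDQ (1.0 equiv), 0 °C to rt; then DBU (3 equiv), rt
Reagents that add atoms: none
Why: Proposed new method: diene 8 and nitroalkene 15 should combine in a normal-demand, strongly asynchronous [4+2] cycloaddition (ring B closes by intermolecular cycloaddition, with C1'–C2' and C5'–C6' formed in one event), the CH2 terminus of the silyl enol ether attacking the chromonyl-bearing β-carbon and the ring CH of the dihydropyran closing onto the nitro-bearing carbon to give 16. DDQ then abstracts hydride from the allylic CH2 at C2' (the cation is an oxocarbenium ion of the ring D oxygen, and the competing C5'–H lies next to the nitro-bearing carbon and is deactivated, so the silyl ether is not at risk), loss of the C5' proton gives the cyclohexa-1,3-diene 17, and DBU expels HNO2 across C1'–C6' with aromatisation as the driving force; the oxidant is added before the base because a secondary nitro group without an acidifying neighbour would only form its nitronate with DBU. The closest known reaction types are the Diels–Alder reaction of 2-silyloxydienes with nitroalkenes, the DDQ aromatisation of silyloxycyclohexadienes to aryl silyl ethers and the base-induced loss of HNO2 from nitrocyclohexadienes. No stereocentre has to be controlled, since the three of 16 (C1' and C6' trans as in the E-alkene, C5' as an endo/exo mixture) are all erased on aromatisation. The step needs regiocontrol, which the silyloxy group on C3' (para to the nitro carbon), the alkyl-substituted C5' terminus (ortho orientation, larger HOMO coefficient at C2') and the small steric demand of the CH2 terminus toward the hindered β-carbon should secure against the opposing pull of the ring D oxygen on C4'. It also needs chemoselectivity for the nitroalkene over the chromone C2=C3 bond and over C2 as a conjugate acceptor, which the much lower LUMO of the nitroalkene and an uncatalysed, base-free cycloaddition (with the diene as limiting partner, so that none is left to consume DDQ) should provide.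

Step 10
Reactants: 18 5,7-bis(benzyloxy)-3-[8-(tert-butyldimethylsilyloxy)-2,2-dimethylchroman-6-yl]-4H-chromen-4-one
Product: 19 5,7-bis(benzyloxy)-3-(8-hydroxy-2,2-dimethylchroman-6-yl)-4H-chromen-4-one
Conditions: Bu4NF, AcOH, THF, 0 °C
Reagents that add atoms: none
Why: fluoride cleavage of an aryl silyl ether (strong Si–F bond, phenoxide leaving group), buffered with acetic acid so that the pyrone ring is not opened by base.

Step 11
Reactants: 19 5,7-bis(benzyloxy)-3-(8-hydroxy-2,2-dimethylchroman-6-yl)-4H-chromen-4-one
Product: 20 5,7-dihydroxy-3-(8-hydroxy-2,2-dimethylchroman-6-yl)-4H-chromen-4-one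
Conditions: H2 (1 atm), 10% Pd/C, EtOAc/MeOH, rt
Reagents that add atoms: none
Why: catalytic hydrogenolysis of benzyl aryl ethers, which at atmospheric pressure and room temperature should leave the chromone C2=C3 bond and the chroman ring untouched if stopped after two equivalents of hydrogen.

**Compound list**
1 | glutaric anhydride | O=C1CCCC(=O)O1 | starting material
2 | 5-hydroxy-5-methylhexanoic acid | CC(C)(O)CCCC(=O)O | intermediate (not isolated)
3 | 6,6-dimethyltetrahydro-2H-pyran-2-one | CC1(C)CCCC(=O)O1 | intermediate
4 | 6,6-dimethyltetrahydro-2H-pyran-2-ol (racemic lactol) | CC1(C)CCCC(O)O1 | intermediate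
5 | 2,2-dimethyl-3,4-dihydro-2H-pyran | CC1(C)CCC=CO1 | intermediate
6 | (6,6-dimethyl-5,6-dihydro-4H-pyran-2-yl)lithium | [Li]C1=CCCC(C)(C)O1 | intermediate (not isolated)
7 | 1-(6,6-dimethyl-5,6-dihydro-4H-pyran-2-yl)ethan-1-one | CC(=O)C1=CCCC(C)(C)O1 | intermediate
8 | tert-butyl{[1-(6,6-dimethyl-5,6-dihydro-4H-pyran-2-yl)ethenyl]oxy}dimethylsilane | C=C(O[Si](C)(C)C(C)(C)C)C1=CCCC(C)(C)O1 | intermediate
9 | 2,4,6-trihydroxyacetophenone | CC(=O)c1c(O)cc(O)cc1O | starting material
10 | 1-[2,4-bis(benzyloxy)-6-hydroxyphenyl]ethan-1-one | CC(=O)c1c(O)cc(OCc2ccccc2)cc1OCc1ccccc1 | intermediate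
11 | N-{[5,7-bis(benzyloxy)-4-oxo-4H-chromen-3-yl]methylidene}-N-methylmethanaminium chloride (chromon-3-ylmethylidene iminium chloride) | C[N+](C)=Cc1coc2cc(OCc3ccccc3)cc(OCc3ccccc3)c2c1=O.[Cl-] | intermediate (not isolated)
12 | 5,7-bis(benzyloxy)-4-oxo-4H-chromene-3-carbaldehyde | O=Cc1coc2cc(OCc3ccccc3)cc(OCc3ccccc3)c2c1=O | intermediate
13 | nitromethane | C[N+](=O)[O-] | starting material
14 | 5,7-bis(benzyloxy)-3-(1-hydroxy-2-nitroethyl)-4H-chromen-4-one (racemic β-nitro alcohol) | O=c1c(C(O)C[N+](=O)[O-])coc2cc(OCc3ccccc3)cc(OCc3ccccc3)c12 | intermediate (not isolated)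
15 | (E)-5,7-bis(benzyloxy)-3-(2-nitroethenyl)-4H-chromen-4-one | O=c1c(/C=C/[N+](=O)[O-])coc2cc(OCc3ccccc3)cc(OCc3ccccc3)c12 | intermediate
16 | 5,7-bis(benzyloxy)-3-[8-(tert-butyldimethylsilyloxy)-2,2-dimethyl-5-nitro-3,4,4a,5,6,7-hexahydro-2H-chromen-6-yl]-4H-chromen-4-one (nitrocyclohexene cycloadduct; racemic; nitro and chromonyl trans; C4a as a mixture of epimers, left open in the SMILES) | O=c1c([C@@H]2CC(O[Si](C)(C)C(C)(C)C)=C3OC(C)(C)CCC3[C@H]2[N+](=O)[O-])coc2cc(OCc3ccccc3)cc(OCc3ccccc3)c12 | intermediate (not isolated)
17 | 5,7-bis(benzyloxy)-3-[8-(tert-butyldimethylsilyloxy)-2,2-dimethyl-5-nitro-3,4,5,6-tetrahydro-2H-chromen-6-yl]-4H-chromen-4-one (nitrocyclohexadiene; racemic; nitro and chromonyl trans) | O=c1c([C@@H]2C=C(O[Si](C)(C)C(C)(C)C)C3=C(CCC(C)(C)O3)[C@H]2[N+](=O)[O-])coc2cc(OCc3ccccc3)cc(OCc3ccccc3)c12 | intermediate (not isolated)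
18 | 5,7-bis(benzyloxy)-3-[8-(tert-butyldimethylsilyloxy)-2,2-dimethylchroman-6-yl]-4H-chromen-4-one | O=c1c(-c2cc(O[Si](C)(C)C(C)(C)C)c3OC(C)(C)CCc3c2)coc2cc(OCc3ccccc3)cc(OCc3ccccc3)c12 | intermediate
19 | 5,7-bis(benzyloxy)-3-(8-hydroxy-2,2-dimethylchroman-6-yl)-4H-chromen-4-one | O=c1c(-c2cc(O)c3OC(C)(C)CCc3c2)coc2cc(OCc3ccccc3)cc(OCc3ccccc3)c12 | intermediate
20 | 5,7-dihydroxy-3-(8-hydroxy-2,2-dimethylchroman-6-yl)-4H-chromen-4-one | CC1(C)CCc2cc(-c3coc4cc(O)cc(O)c4c3=O)cc(O)c2O1 | target

**Step count**
Total: 11 steps. Longest linear sequence: 8 steps (steps 1–5, 9, 10, 11).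

**Steps most likely to fail**

1. Step 9 (the proposed new method). The cycloaddition may lose regiocontrol, with bonding through the ring CH terminus under the influence of the ring D oxygen. The nitroalkene may instead react as a heterodiene with the silyl enol ether and give a cyclic nitronate, or the enol ether may add in a conjugate sense with silyl transfer and no ring closure. DDQ may dehydrogenate further instead of leaving HNO2 to be lost. The fallback uses known chemistry: ring B is brought in as a finished arene and joined to C3 of the chromone by Suzuki–Miyaura coupling. It sets out from 10. Heating 10 with Me2NCH(OMe)2 in toluene should give (E)-1-[2,4-bis(benzyloxy)-6-hydroxyphenyl]-3-(dimethylamino)prop-2-en-1-one F1 by condensation at the acetyl methyl group. Iodine and pyridine in CHCl3 should then close ring C with iodination and give 5,7-bis(benzyloxy)-3-iodo-4H-chromen-4-one F2 as the halide partner. For the boron partner, bought catechol and 2-methylbut-3-en-2-ol in formic acid should give 2,2-dimethylchroman-8-ol F3 by Friedel–Crafts prenylation ortho to a hydroxyl and cyclisation. TBSCl and imidazole in DMF should give tert-butyl[(2,2-dimethylchroman-8-yl)oxy]dimethylsilane F4 as the protected arene. C–H borylation with [Ir(OMe)(cod)]2, 4,4'-di-tert-butyl-2,2'-bipyridine and B2pin2 should give tert-butyl{[2,2-dimethyl-6-(4,4,5,5-tetramethyl-1,3,2-dioxaborolan-2-yl)chroman-8-yl]oxy}dimethylsilane F5 by reaction at C6, the only ring C–H without an ortho substituent. Coupling of F2 with F5 (Pd(dppf)Cl2, K3PO4, dioxane/H2O, 80 °C) comes back to the route at 18.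

2. Step 8. The amine or the nitronate may attack C2 and open the pyrone ring, and the nitroalkene may oligomerise under the basic dehydration. The fallback sets out from 12 and avoids both nitromethane and the nitro alcohol. Knoevenagel–Doebner condensation with malonic acid in pyridine at 90 °C should give (E)-3-[5,7-bis(benzyloxy)-4-oxo-4H-chromen-3-yl]prop-2-enoic acid F6 as the E-configured acrylic acid. Decarboxylative nitration of F6 (t-BuONO, TEMPO, MeCN, 50 °C, air) comes back to the route at 15.

3. Step 4. Metalation of the volatile enol ether may be incomplete, or the vinyllithium may deprotonate the enolisable amide instead of adding to it. The fallback sets out from lactone 3 and bypasses steps 2 to 4, making the C–C bond by cross-coupling. KN(SiMe3)2 and (PhO)2P(O)Cl in THF at −78 °C should give 6,6-dimethyl-5,6-dihydro-4H-pyran-2-yl diphenyl phosphate F7 by O-phosphorylation of the lactone enolate. Stille coupling with tributyl(1-ethoxyvinyl)stannane (Pd(PPh3)4, LiCl, THF, reflux) should give 6-(1-ethoxyethenyl)-2,2-dimethyl-3,4-dihydro-2H-pyran F8 as a bis(enol ether). Dilute aqueous oxalic acid in THF at 0 °C should hydrolyse only the acyclic enol ether of F8 and comes back to the route at 7.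

**Further compounds**
F1 | step 9 | (E)-1-[2,4-bis(benzyloxy)-6-hydroxyphenyl]-3-(dimethylamino)prop-2-en-1-one | CN(C)/C=C/C(=O)c1c(O)cc(OCc2ccccc2)cc1OCc1ccccc1
F2 | step 9 | 5,7-bis(benzyloxy)-3-iodo-4H-chromen-4-one | O=c1c(I)coc2cc(OCc3ccccc3)cc(OCc3ccccc3)c12
F3 | step 9 | 2,2-dimethylchroman-8-ol | CC1(C)CCc2cccc(O)c2O1
F4 | step 9 | tert-butyl[(2,2-dimethylchroman-8-yl)oxy]dimethylsilane | CC1(C)CCc2cccc(O[Si](C)(C)C(C)(C)C)c2O1
F5 | step 9 | tert-butyl{[2,2-dimethyl-6-(4,4,5,5-tetramethyl-1,3,2-dioxaborolan-2-yl)chroman-8-yl]oxy}dimethylsilane | CC1(C)CCc2cc(B3OC(C)(C)C(C)(C)O3)cc(O[Si](C)(C)C(C)(C)C)c2O1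
F6 | step 8 | (E)-3-[5,7-bis(benzyloxy)-4-oxo-4H-chromen-3-yl]prop-2-enoic acid | O=C(O)/C=C/c1coc2cc(OCc3ccccc3)cc(OCc3ccccc3)c2c1=O
F7 | step 4 | 6,6-dimethyl-5,6-dihydro-4H-pyran-2-yl diphenyl phosphate | CC1(C)CCC=C(OP(=O)(Oc2ccccc2)Oc2ccccc2)O1
F8 | step 4 | 6-(1-ethoxyethenyl)-2,2-dimethyl-3,4-dihydro-2H-pyran | CCOC(=C)C1=CCCC(C)(C)O1
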